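With the carboxyl carbon as C1, the cyclopentenone comprises C9–C13: C9 carries the acetate and the acid chain, C12 is the carbonyl and C13 the pentenyl-bearing CH. The route rests on disconnecting ring bond C9–C13. Because the fully substituted, oxygenated C9 sits in a 1,5 relationship to C13, a rhodium carbenoid generated at C13 can exchange the C–H bond of an ordinary secondary silyl ether for the ring C–C bond; one operation closes the five-membered ring and creates the quaternary stereocentre with retention. The precursor is an acyclic (6R)-6-silyloxy-2-diazo-3-oxotetradecanedioate, its single stereocentre coming from an asymmetric ketone hydrogenation; tert-butyl ester and triethylsilyl ether allow purely acidic unmasking later.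

Key step: step 7

Remark 1: the sense of induction in step 2 is assumed to follow that known for 4-oxopentanoate esters ((R)-BINAP gives the (R)-lactone); were it opposite for this substrate, the (S)-ligand would be used with no other change.
Remark 2: the C13 epimer with the pentenyl group trans to the octanoate chain (cis to the C9 oxygen) is assumed to be the more stable one, so that acid equilibration in step 11 should deliver the target configuration.

Step 1
Reactants: 1 ethyl 3-iodopropanoate; 2 methyl 9-chloro-9-oxononanoate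
Product: 4 methyl 12-ethoxy-9,12-dioxododecanoate, via zinc homoenolate 3 (not isolated)
Conditions: Zn dust (activated with BrCH2CH2Br, Me3SiCl), THF, 35 °C; then 2, Pd(PPh3)4 (3 mol %), THF/toluene, 0 °C to rt
Reagents that add atoms: none
Why: Zinc inserts into the C–I bond to give the ester-tolerant homoenolate 3, which is acylated by the acid chloride under zerovalent palladium catalysis (Negishi-type acylation of a β-zincio ester) without touching either ester.

Step 2
Reactants: 4 methyl 12-ethoxy-9,12-dioxododecanoate
Product: 6 methyl 8-[(2R)-5-oxooxolan-2-yl]octanoate, via hydroxy diester 5 (not isolated)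
Conditions: H2 (50 atm), RuCl2[(R)-binap](dmf)n (0.5 mol %), MeOH, 50 °C; then TsOH (cat.), toluene, 60 °C
Reagents that add atoms: none
Why: Noyori hydrogenation, in which the γ-ester carbonyl and the ketone chelate ruthenium so that hydride reaches one ketone face and sets C9 (R expected with the (R)-ligand); the hydroxy ester 5 then lactonises under acid, and methanol as solvent means any ester exchange leaves the C1 methyl ester unchanged.

Step 3
Reactants: 6 methyl 8-[(2R)-5-oxooxolan-2-yl]octanoate
Product: 7 methyl (9R)-9-hydroxy-12-[methoxy(methyl)amino]-12-oxododecanoate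
Conditions: MeNHOMe·HCl, AlMe3, CH2Cl2, 0 °C; aq. potassium sodium tartrate work-up
Reagents that add atoms: N,O-dimethylhydroxylamine hydrochloride, CNOC.Cl
Why: Weinreb aminolysis, in which the aluminium amide opens the γ-lactone at 0 °C much faster than it attacks the unactivated methyl ester, and the stereocentre is not involved.

Step 4
Reactants: 7 methyl (9R)-9-hydroxy-12-[methoxy(methyl)amino]-12-oxododecanoate
Product: 8 methyl (9R)-12-[methoxy(methyl)amino]-12-oxo-9-(triethylsilyloxy)dodecanoate
Conditions: Et3SiCl, imidazole, DMF, 0 °C to rt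
Reagents that add atoms: chlorotriethylsilane, CC[Si](Cl)(CC)CC
Why: Standard imidazole-mediated silylation of a secondary alcohol stops relactonisation and installs the electron-releasing, weakly basic oxygen substituent needed in step 7; triethylsilyl is chosen because the ether becomes tertiary after step 7 and must later come off with acid alone.

Step 5
Reactants: 8 methyl (9R)-12-[methoxy(methyl)amino]-12-oxo-9-(triethylsilyloxy)dodecanoate; 9 tert-butyl acetate
Product: 11 methyl (9R)-14-tert-butoxy-12,14-dioxo-9-(triethylsilyloxy)tetradecanoate, via lithium enolate 10 (not isolated)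
Conditions: LiN(iPr)2, 9, THF, −78 °C; then 8, −78 to −40 °C; aq. NH4Cl
Reagents that add atoms: none
Why: Claisen-type acylation of a lithium ester enolate by a Weinreb amide, whose chelated tetrahedral adduct survives until work-up so that over-addition is excluded; at −78 °C the enolate should not condense with the remote methyl ester, and the tert-butyl ester is chosen so that it can later be removed by acid instead of a hot nucleophilic dealkoxycarbonylation.

Step 6
Reactants: 11 methyl (9R)-14-tert-butoxy-12,14-dioxo-9-(triethylsilyloxy)tetradecanoate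
Product: 12 methyl (9R)-14-tert-butoxy-13-diazo-12,14-dioxo-9-(triethylsilyloxy)tetradecanoate [the 1-tert-butyl 14-methyl (6R)-2-diazo-3-oxo-6-(triethylsilyloxy)tetradecanedioate]
Conditions: 4-acetamidobenzenesulfonyl azide, Et3N, MeCN, 0 °C to rt
Reagents that add atoms: 4-acetamidobenzenesulfonyl azide, CC(=O)Nc1ccc(cc1)S(=O)(=O)N=[N+]=[N-]
Why: Regitz diazo transfer to the active methylene of the β-keto ester; no other position is acidic enough to react with the amine base.

Step 7
Reactants: 12 methyl (9R)-14-tert-butoxy-13-diazo-12,14-dioxo-9-(triethylsilyloxy)tetradecanoate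
Product: 13 tert-butyl (2R)-2-(8-methoxy-8-oxooctyl)-5-oxo-2-(triethylsilyloxy)cyclopentane-1-carboxylate (C1 of the ring, i.e. C13, enolisable and undefined)
Conditions: Rh2(OAc)4 (1 mol %), CH2Cl2 (high dilution, slow addition of 12), rt to 40 °C
Reagents that add atoms: none
Why: Rh2(OAc)4 decomposes the diazo group of 12 with loss of N2 to an electrophilic rhodium carbenoid at C13 (rhodium remaining divalent), and the carbenoid carbon inserts into the C9–H bond through a three-centre, hydride-transfer-like transition state that then releases the catalyst. The closest known reaction type is the dirhodium-catalysed intramolecular 1,5 C–H insertion of α-diazo β-keto esters to 2-alkoxycarbonylcyclopentanones, including insertion into oxygen-activated methines. The cyclopentanone ring is closed in the 1,5 mode, by joining the carbenoid carbon to the carbon five atoms along the keto chain (C13 to C9). The quaternary stereocentre C9 is controlled by the substrate alone: C–C replaces C–H with retention, so the R carbinol configuration from step 2 is transferred, while C13 stays enolisable and undefined. The step needs site selectivity for the C9 methine over the C10 and C8 methylenes, the tert-butyl methyl groups and the ether oxygen; the donor oxygen makes C9–H the most hydridic bond, a five-membered transition state is preferred over four- and six-membered ones, the ester conformation holds the tert-butyl group away from the carbenoid, and the hindered, weakly basic silyl ether oxygen is a poor ylide former.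

Step 8
Reactants: 13 tert-butyl (2R)-2-(8-methoxy-8-oxooctyl)-5-oxo-2-(triethylsilyloxy)cyclopentane-1-carboxylate; 14 (Z)-1-bromopent-2-ene
Product: 15 tert-butyl (2R)-2-(8-methoxy-8-oxooctyl)-5-oxo-1-[(2Z)-pent-2-en-1-yl]-2-(triethylsilyloxy)cyclopentane-1-carboxylate (mixture at C1 of the ring)
Conditions: Cs2CO3, acetone, 0 °C to rt
Reagents that add atoms: none
Why: C-alkylation of the stabilised β-keto ester enolate with a reactive primary allylic bromide (SN2, Z geometry retained) makes C13 quaternary; its configuration is immaterial because C13 is re-set in step 11, and the mild carbonate base at or below room temperature is chosen to keep loss of the β-silyloxy group from the enolate slow.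

Step 9
Reactants: 15 tert-butyl (2R)-2-(8-methoxy-8-oxooctyl)-5-oxo-1-[(2Z)-pent-2-en-1-yl]-2-(triethylsilyloxy)cyclopentane-1-carboxylate
Product: 16 tert-butyl (5R)-5-(8-methoxy-8-oxooctyl)-1-[(2Z)-pent-2-en-1-yl]-5-(triethylsilyloxy)-2-(trimethylsilyloxy)cyclopent-2-ene-1-carboxylate
Conditions: LiN(SiMe3)2, Me3SiCl, THF, −78 °C to 0 °C
Reagents that add atoms: chlorotrimethylsilane, C[Si](C)(C)Cl
Why: With C13 quaternary the ketone can enolise only towards C11, so amide deprotonation with in situ silylation should give a single silyl enol ether; the ketone is far more acidic than the α-position of the methyl ester.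

Step 10
Reactants: 16 tert-butyl (5R)-5-(8-methoxy-8-oxooctyl)-1-[(2Z)-pent-2-en-1-yl]-5-(triethylsilyloxy)-2-(trimethylsilyloxy)cyclopent-2-ene-1-carboxylate
Product: 17 tert-butyl (5R)-5-(8-methoxy-8-oxooctyl)-2-oxo-1-[(2Z)-pent-2-en-1-yl]-5-(triethylsilyloxy)cyclopent-3-ene-1-carboxylate
Conditions: Pd(OAc)2 (1.1 equiv), MeCN, rt
Reagents that add atoms: none
Why: Saegusa–Ito oxidation, in which the silyl enol ether gives an oxa-π-allyl species of divalent palladium and β-hydride elimination of a C10 hydrogen forms the C10=C11 enone; the isolated Z alkene and both esters should be inert.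

Step 11
Reactants: 17 tert-butyl (5R)-5-(8-methoxy-8-oxooctyl)-2-oxo-1-[(2Z)-pent-2-en-1-yl]-5-(triethylsilyloxy)cyclopent-3-ene-1-carboxylate
Product: 19 methyl 8-[(1R,5R)-1-hydroxy-4-oxo-5-[(2Z)-pent-2-en-1-yl]cyclopent-2-en-1-yl]octanoate, via keto acid 18 (not isolated)
Conditions: TFA/CH2Cl2 (1:3), H2O (3 equiv), 0 °C to rt; evaporate; toluene, 50 °C
Reagents that add atoms: none
Why: Acidolysis removes the tert-butyl ester and the tertiary triethylsilyl ether, and the β-keto acid 18 loses CO2 through the cyclic six-membered transition state on warming; loss of the C9 oxygen is disfavoured in the enone series because it would lead to a cyclopentadienyl-type cation or a cyclopentadienone, and C13 is set on ketonisation of the dienol, which is reversible under acid and should settle on the isomer with the pentenyl group trans to the octanoate chain.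

Step 12
Reactants: 19 methyl 8-[(1R,5R)-1-hydroxy-4-oxo-5-[(2Z)-pent-2-en-1-yl]cyclopent-2-en-1-yl]octanoate
Product: 20 methyl 8-[(1R,5R)-1-acetoxy-4-oxo-5-[(2Z)-pent-2-en-1-yl]cyclopent-2-en-1-yl]octanoate
Conditions: Ac2O, Sc(OTf)3 (2 mol %), MeCN, −20 °C
Reagents that add atoms: acetic anhydride, CC(=O)OC(C)=O
Why: Lewis acid-catalysed acylation esterifies hindered tertiary alcohols at low temperature without base, which avoids base-induced loss of the C9 oxygen or retro-aldol opening of the β-hydroxy ketone.

Step 13
Reactants: 20 methyl 8-[(1R,5R)-1-acetoxy-4-oxo-5-[(2Z)-pent-2-en-1-yl]cyclopent-2-en-1-yl]octanoate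
Product: 21 8-[(1R,5R)-1-acetoxy-4-oxo-5-[(2Z)-pent-2-en-1-yl]cyclopent-2-en-1-yl]octanoic acid
Conditions: pig liver esterase, phosphate buffer pH 7.0/acetone (9:1), 25 °C
Reagents that add atoms: water, O
Why: Enzymatic ester hydrolysis at neutral pH, in which the esterase should accept the unhindered terminal methyl ester but not the tertiary acetate on a quaternary carbon, and the neutral medium leaves the base-labile 4-acetoxycyclopentenone and C13 untouched.

Compound list
1 | ethyl 3-iodopropanoate | CCOC(=O)CCI | starting material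
2 | methyl 9-chloro-9-oxononanoate | COC(=O)CCCCCCCC(=O)Cl | starting material
3 | (3-ethoxy-3-oxopropyl)zinc iodide | CCOC(=O)CC[Zn]I | intermediate (not isolated)
4 | methyl 12-ethoxy-9,12-dioxododecanoate | CCOC(=O)CCC(=O)CCCCCCCC(=O)OC | intermediate
5 | methyl (9R)-12-ethoxy-9-hydroxy-12-oxododecanoate | CCOC(=O)CC[C@H](O)CCCCCCCC(=O)OC | intermediate (not isolated)
6 | methyl 8-[(2R)-5-oxooxolan-2-yl]octanoate | O=C1CC[C@@H](CCCCCCCC(=O)OC)O1 | intermediate
7 | methyl (9R)-9-hydroxy-12-[methoxy(methyl)amino]-12-oxododecanoate | CON(C)C(=O)CC[C@H](O)CCCCCCCC(=O)OC | intermediate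
8 | methyl (9R)-12-[methoxy(methyl)amino]-12-oxo-9-(triethylsilyloxy)dodecanoate | CON(C)C(=O)CC[C@H](O[Si](CC)(CC)CC)CCCCCCCC(=O)OC | intermediate
9 | tert-butyl acetate | CC(=O)OC(C)(C)C | starting material
10 | lithium enolate of tert-butyl acetate | C=C(O[Li])OC(C)(C)C | intermediate (not isolated)
11 | methyl (9R)-14-tert-butoxy-12,14-dioxo-9-(triethylsilyloxy)tetradecanoate | CC(C)(C)OC(=O)CC(=O)CC[C@H](O[Si](CC)(CC)CC)CCCCCCCC(=O)OC | intermediate
12 | methyl (9R)-14-tert-butoxy-13-diazo-12,14-dioxo-9-(triethylsilyloxy)tetradecanoate | CC(C)(C)OC(=O)C(=[N+]=[N-])C(=O)CC[C@H](O[Si](CC)(CC)CC)CCCCCCCC(=O)OC | intermediate (key-step precursor)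
13 | tert-butyl (2R)-2-(8-methoxy-8-oxooctyl)-5-oxo-2-(triethylsilyloxy)cyclopentane-1-carboxylate | CC(C)(C)OC(=O)C1C(=O)CC[C@@]1(CCCCCCCC(=O)OC)O[Si](CC)(CC)CC | intermediate (key-step product)
14 | (Z)-1-bromopent-2-ene | CC/C=C\CBr | starting material
15 | tert-butyl (2R)-2-(8-methoxy-8-oxooctyl)-5-oxo-1-[(2Z)-pent-2-en-1-yl]-2-(triethylsilyloxy)cyclopentane-1-carboxylate | CC/C=C\CC1(C(=O)OC(C)(C)C)C(=O)CC[C@@]1(CCCCCCCC(=O)OC)O[Si](CC)(CC)CC | intermediate
16 | tert-butyl (5R)-5-(8-methoxy-8-oxooctyl)-1-[(2Z)-pent-2-en-1-yl]-5-(triethylsilyloxy)-2-(trimethylsilyloxy)cyclopent-2-ene-1-carboxylate | CC/C=C\CC1(C(=O)OC(C)(C)C)C(O[Si](C)(C)C)=CC[C@@]1(CCCCCCCC(=O)OC)O[Si](CC)(CC)CC | intermediate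
17 | tert-butyl (5R)-5-(8-methoxy-8-oxooctyl)-2-oxo-1-[(2Z)-pent-2-en-1-yl]-5-(triethylsilyloxy)cyclopent-3-ene-1-carboxylate | CC/C=C\CC1(C(=O)OC(C)(C)C)C(=O)C=C[C@@]1(CCCCCCCC(=O)OC)O[Si](CC)(CC)CC | intermediate
18 | (5R)-5-hydroxy-5-(8-methoxy-8-oxooctyl)-2-oxo-1-[(2Z)-pent-2-en-1-yl]cyclopent-3-ene-1-carboxylic acid | CC/C=C\CC1(C(=O)O)C(=O)C=C[C@@]1(CCCCCCCC(=O)OC)O | intermediate (not isolated)
19 | methyl 8-[(1R,5R)-1-hydroxy-4-oxo-5-[(2Z)-pent-2-en-1-yl]cyclopent-2-en-1-yl]octanoate | CC/C=C\C[C@H]1C(=O)C=C[C@@]1(CCCCCCCC(=O)OC)O | intermediate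
20 | methyl 8-[(1R,5R)-1-acetoxy-4-oxo-5-[(2Z)-pent-2-en-1-yl]cyclopent-2-en-1-yl]octanoate | CC/C=C\C[C@H]1C(=O)C=C[C@@]1(CCCCCCCC(=O)OC)OC(C)=O | intermediate
21 | 8-[(1R,5R)-1-acetoxy-4-oxo-5-[(2Z)-pent-2-en-1-yl]cyclopent-2-en-1-yl]octanoic acid | CC/C=C\C[C@H]1C(=O)C=C[C@@]1(CCCCCCCC(=O)O)OC(C)=O | target

Total step count: 13. Longest linear sequence: 13 steps (from 1 and 2 to 21); 9 and 14 are commercial and enter at steps 5 and 8.

Steps most likely to fail

Step 7. The carbenoid may be diverted: stepwise hydride abstraction at C9 could erode retention or end in loss of the silyloxy group, or the ether oxygen could capture the carbenoid. The fallback closes the ring by condensation and makes the C9–O bond by catalytic asymmetric conjugate borylation. It sets out from 11: HF·pyridine (THF, 0 °C) removes the silyl group to give the hydroxy keto ester F1 (in equilibrium with its cyclic hemiketal); Dess–Martin periodinane (CH2Cl2) gives the diketone F2; piperidine/AcOH (toluene, 60 °C) effects intramolecular Knoevenagel condensation of the active methylene C13 onto the C9 ketone to give the cyclopentenone ester F3; conjugate borylation (B2pin2, CuCl, NaOtBu, a chiral bisphosphine such as QuinoxP*, MeOH, THF, with the ligand enantiomer chosen for boron delivery to the face that gives the 2S centre) gives the tertiary boronate F4; NaBO3·4H2O (THF/H2O, 0 °C) oxidises the C–B bond with retention to the tertiary alcohol F5; Et3SiOTf/2,6-lutidine (CH2Cl2, −78 °C) silylates it, and the route is rejoined at 13.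

Step 8. C-alkylation at the congested C13 may be outrun by loss of triethylsilanolate from the enolate or by O-alkylation. The fallback builds the side chain in stages under neutral conditions. It sets out from 13: Tsuji–Trost allylation (allyl methyl carbonate, Pd(PPh3)4 cat., THF, rt, zerovalent palladium) gives the C-allyl keto ester F6; ozonolysis (O3, CH2Cl2, −78 °C; then PPh3) gives the aldehyde F7; cis-selective Wittig olefination with propylidenetriphenylphosphorane (from propyltriphenylphosphonium bromide and NaN(SiMe3)2, THF, −78 °C) installs the Z alkene, and the route is rejoined at 15.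

Step 11. The one-pot acidolysis may be unclean: desilylation may be incomplete, acid may add across the side-chain alkene while the free acid and alcohol are present, or the C13 epimers may fail to equilibrate. The fallback separates the events and installs the acetate while C13 is still quaternary and base-stable. It sets out from 17: HF·pyridine (THF, 0 °C to rt) gives the tertiary alcohol F8; Ac2O, DMAP, Et3N (CH2Cl2, rt) gives the tertiary acetate F9; TFA/CH2Cl2 (0 °C) then cleaves only the tert-butyl ester to the keto acid F10, which is decarboxylated in warm toluene, and the route is rejoined at 20, so that step 12 is not needed.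

Further compounds
F1 | step 7 | methyl (9R)-14-tert-butoxy-9-hydroxy-12,14-dioxotetradecanoate | CC(C)(C)OC(=O)CC(=O)CC[C@H](O)CCCCCCCC(=O)OC
F2 | step 7 | methyl 14-tert-butoxy-9,12,14-trioxotetradecanoate | CC(C)(C)OC(=O)CC(=O)CCC(=O)CCCCCCCC(=O)OC
F3 | step 7 | tert-butyl 2-(8-methoxy-8-oxooctyl)-5-oxocyclopent-1-ene-1-carboxylate | CC(C)(C)OC(=O)C1=C(CCCCCCCC(=O)OC)CCC1=O
F4 | step 7 | tert-butyl (2S)-2-(8-methoxy-8-oxooctyl)-5-oxo-2-(4,4,5,5-tetramethyl-1,3,2-dioxaborolan-2-yl)cyclopentane-1-carboxylate | CC(C)(C)OC(=O)C1C(=O)CC[C@@]1(CCCCCCCC(=O)OC)B2OC(C)(C)C(C)(C)O2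
F5 | step 7 | tert-butyl (2R)-2-hydroxy-2-(8-methoxy-8-oxooctyl)-5-oxocyclopentane-1-carboxylate | CC(C)(C)OC(=O)C1C(=O)CC[C@@]1(CCCCCCCC(=O)OC)O
F6 | step 8 | tert-butyl (2R)-2-(8-methoxy-8-oxooctyl)-5-oxo-1-(prop-2-en-1-yl)-2-(triethylsilyloxy)cyclopentane-1-carboxylate | C=CCC1(C(=O)OC(C)(C)C)C(=O)CC[C@@]1(CCCCCCCC(=O)OC)O[Si](CC)(CC)CC
F7 | step 8 | tert-butyl (2R)-2-(8-methoxy-8-oxooctyl)-5-oxo-1-(2-oxoethyl)-2-(triethylsilyloxy)cyclopentane-1-carboxylate | O=CCC1(C(=O)OC(C)(C)C)C(=O)CC[C@@]1(CCCCCCCC(=O)OC)O[Si](CC)(CC)CC
F8 | step 11 | tert-butyl (5R)-5-hydroxy-5-(8-methoxy-8-oxooctyl)-2-oxo-1-[(2Z)-pent-2-en-1-yl]cyclopent-3-ene-1-carboxylate | CC/C=C\CC1(C(=O)OC(C)(C)C)C(=O)C=C[C@@]1(CCCCCCCC(=O)OC)O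
F9 | step 11 | tert-butyl (5R)-5-acetoxy-5-(8-methoxy-8-oxooctyl)-2-oxo-1-[(2Z)-pent-2-en-1-yl]cyclopent-3-ene-1-carboxylate | CC/C=C\CC1(C(=O)OC(C)(C)C)C(=O)C=C[C@@]1(CCCCCCCC(=O)OC)OC(C)=O
F10 | step 11 | (5R)-5-acetoxy-5-(8-methoxy-8-oxooctyl)-2-oxo-1-[(2Z)-pent-2-en-1-yl]cyclopent-3-ene-1-carboxylic acid | CC/C=C\CC1(C(=O)O)C(=O)C=C[C@@]1(CCCCCCCC(=O)OC)OC(C)=O
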